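**Retrosynthetic overview**
1. The macrocycle is closed last, at C4=C5, by ring-closing metathesis of a vinyl/isopropenyl diene.
2. The C6 tiglate comes from Mitsunobu inversion of a 6R alcohol; the lactone and C7/C8 come from a late allylboration–lactonisation joining an east aldehyde (C1–C4, C8–C10, C14, C15) and a west allylboronate (C5–C7, C11–C13).
3. East: 3(2H)-furanone from an α'-hydroxy ynone; C10 from D-lactic acid by Seebach alkylation.
4. West: (R)-but-3-ene-1,2-diol → silyloxy ynoate → hydroalumination/borylmethylation to a geometrically defined 2-(methoxycarbonyl)allylboronate.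
5. Ring order: furanone (east branch), α-methylene lactone (at the union), ten-membered carbocycle (last step).

Assumption: atom labels follow germacrane numbering (C1 ketone carbon, C3 and C10 the oxygen-bridged carbons, C12 lactone carbonyl, C13 exocyclic methylene); D-lactic acid and (R)-but-3-ene-1,2-diol are taken as purchasable.

**East branch**

Step 1
Reactants: 1 (R)-lactic acid
Product: 2 (2R,5R)-2-tert-butyl-5-methyl-1,3-dioxolan-4-one
Conditions: t-BuCHO, TsOH·H2O (cat.), H2SO4 (cat.), pentane, reflux, Dean–Stark; recrystallise from Et2O/pentane, −78 °C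
Reagents that add atoms: pivaldehyde (2,2-dimethylpropanal), CC(C)(C)C=O
Why: Acid-catalysed acetalisation (Seebach self-regeneration of stereocentres) under thermodynamic control gives the cis dioxolanone, the new acetal centre (2R) being dictated by the lactate centre and upgraded by crystallisation.

Step 2
Reactants: 2 (2R,5R)-2-tert-butyl-5-methyl-1,3-dioxolan-4-one; 3 allyl bromide (3-bromoprop-1-ene)
Product: 5 (2R,5S)-2-tert-butyl-5-methyl-5-(prop-2-en-1-yl)-1,3-dioxolan-4-one, via lithium enolate 4 (not isolated)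
Conditions: LiN(i-Pr)2, THF, −78 °C; then 3, −78 → −30 °C
Reagents that add atoms: none
Why: Seebach enolate alkylation: the planar enolate is allylated on the face opposite the tert-butyl group, so the quaternary centre (future C10, S) is formed with net retention of the lactate configuration.

Step 3
Reactants: 5 (2R,5S)-2-tert-butyl-5-methyl-5-(prop-2-en-1-yl)-1,3-dioxolan-4-one
Product: 7 2-[(2R,4S)-2-tert-butyl-4-methyl-5-oxo-1,3-dioxolan-4-yl]acetaldehyde, via ozonide 6 (not isolated)
Conditions: O3, CH2Cl2, −78 °C; then PPh3, −78 °C → rt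
Reagents that add atoms: ozone, [O-][O+]=O
Why: Ozonolysis with reductive work-up cleaves the only alkene to the C8 aldehyde without touching the acylal or the quaternary centre.

Step 4
Reactants: 7 2-[(2R,4S)-2-tert-butyl-4-methyl-5-oxo-1,3-dioxolan-4-yl]acetaldehyde
Product: 9 (3S)-3-hydroxy-3-methyloxolan-2-one, via hydroxyethyl dioxolanone 8 (not isolated)
Conditions: NaBH4, MeOH, −20 °C; AcOH quench; then TsOH·H2O (cat.), CH2Cl2, rt
Reagents that add atoms: none
Why: Borohydride reduction of the aldehyde followed by acid-catalysed intramolecular transesterification (lactonisation) expels pivaldehyde and carries the intact quaternary centre into a lactone that masks C8 as an alcohol.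

Step 5
Reactants: 9 (3S)-3-hydroxy-3-methyloxolan-2-one; 10 2-methylbut-1-en-3-yne
Product: 12 (3S)-1,3-dihydroxy-3,7-dimethyloct-7-en-5-yn-4-one, via lithium acetylide 11 (not isolated)
Conditions: 10 (3.2 equiv), n-BuLi (3.0 equiv), THF, −78 °C; then 9, −78 → −40 °C; AcOH, −78 °C
Reagents that add atoms: none
Why: Nucleophilic acyl addition of the lithium acetylide to the lactone stops at the tetrahedral alkoxide (adjacent alkoxide and low temperature prevent a second addition) and opens on work-up to the ynone, leaving the stereocentre untouched.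

Step 6
Reactants: 12 (3S)-1,3-dihydroxy-3,7-dimethyloct-7-en-5-yn-4-one
Product: 14 (2S)-2-(2-hydroxyethyl)-2-methyl-5-(prop-1-en-2-yl)furan-3(2H)-one, via enaminone 13 (not isolated)
Conditions: Et2NH, EtOH, rt; then 10% aq. AcOH, rt
Reagents that add atoms: none
Why: Amine-mediated cycloisomerisation of an α'-hydroxy ynone (conjugate addition of Et2NH, then addition–elimination by the tertiary hydroxyl) is the classical 3(2H)-furanone synthesis, and the primary alcohol cannot compete because it would have to form a seven-membered ring.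

Step 7
Reactants: 14 (2S)-2-(2-hydroxyethyl)-2-methyl-5-(prop-1-en-2-yl)furan-3(2H)-one
Product: 15 2-[(2S)-2-methyl-3-oxo-5-(prop-1-en-2-yl)-2,3-dihydrofuran-2-yl]acetaldehyde
Conditions: Dess–Martin periodinane, NaHCO3, CH2Cl2, 0 °C → rt; used crude
Reagents that add atoms: none
Why: Buffered Dess–Martin oxidation gives the aldehyde under non-basic conditions, avoiding β-elimination of the furanone oxygen.

**West branch**

Step 8
Reactants: 16 (2R)-but-3-ene-1,2-diol
Product: 17 (3R)-3,4-bis[(tert-butyldimethylsilyl)oxy]but-1-ene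
Conditions: TBSCl (2.5 equiv), imidazole, DMF, rt
Reagents that add atoms: tert-butyldimethylsilyl chloride, CC(C)(C)[Si](C)(C)Cl
Why: Standard silyl ether formation protects both hydroxyls without affecting the stereocentre (future C6).

Step 9
Reactants: 17 (3R)-3,4-bis[(tert-butyldimethylsilyl)oxy]but-1-ene
Product: 18 (2R)-2-[(tert-butyldimethylsilyl)oxy]but-3-en-1-ol
Conditions: camphorsulfonic acid (0.1 equiv), MeOH/CH2Cl2 1:1, 0 °C
Reagents that add atoms: none
Why: Acid-catalysed methanolysis (selective desilylation) removes the unhindered primary silyl ether much faster than the secondary allylic one.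

Step 10
Reactants: 18 (2R)-2-[(tert-butyldimethylsilyl)oxy]but-3-en-1-ol
Product: 19 (2R)-2-[(tert-butyldimethylsilyl)oxy]but-3-enal
Conditions: Dess–Martin periodinane, NaHCO3, CH2Cl2, 0 °C; used at once
Reagents that add atoms: none
Why: Dess–Martin oxidation is non-basic, so the α-silyloxy β,γ-unsaturated aldehyde forms without racemisation or migration of the alkene into conjugation.

Step 11
Reactants: 19 (2R)-2-[(tert-butyldimethylsilyl)oxy]but-3-enal
Product: 20 (3R)-1,1-dibromo-3-[(tert-butyldimethylsilyl)oxy]penta-1,4-diene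
Conditions: CBr4 (2 equiv), PPh3 (4 equiv), CH2Cl2, 0 °C; then 19, −78 → 0 °C
Reagents that add atoms: carbon tetrabromide, BrC(Br)(Br)Br
Why: Corey–Fuchs dibromo-olefination (Wittig-type reaction of Ph3P=CBr2) adds C11 under base-free conditions that preserve the stereocentre.

Step 12
Reactants: 20 (3R)-1,1-dibromo-3-[(tert-butyldimethylsilyl)oxy]penta-1,4-diene
Product: 22 methyl (4R)-4-[(tert-butyldimethylsilyl)oxy]hex-5-en-2-ynoate, via lithium acetylide 21 (not isolated)
Conditions: n-BuLi (2.1 equiv), THF, −78 °C; then ClCO2Me, −78 → 0 °C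
Reagents that add atoms: methyl chloroformate, COC(=O)Cl
Why: The second Corey–Fuchs stage (Br/Li exchange, Fritsch–Buttenberg–Wiechell rearrangement, deprotonation) gives the lithium acetylide, whose acylation installs C12 as the methyl ester.

Step 13
Reactants: 22 methyl (4R)-4-[(tert-butyldimethylsilyl)oxy]hex-5-en-2-ynoate
Product: 24 methyl (2Z,4R)-4-[(tert-butyldimethylsilyl)oxy]-2-[(4,4,5,5-tetramethyl-1,3,2-dioxaborolan-2-yl)methyl]hexa-2,5-dienoate, via vinylalane 23 (not isolated)
Conditions: i-Bu2AlH (1.3 equiv), HMPA, THF, 0 °C; then ICH2Bpin, 0 °C → rt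
Reagents that add atoms: 2-(iodomethyl)-4,4,5,5-tetramethyl-1,3,2-dioxaborolane, ICB1OC(C)(C)C(C)(C)O1
Why: syn-1,4-Hydroalumination of the ynoate gives the α-aluminated enoate, and its alkylation by the iodomethylboronate (boron ate complex, 1,2-shift) proceeds with retention, fixing C6 cis to the ester as needed for an anti-selective allylboration.

**Union and endgame**

Step 14
Reactants: 15 2-[(2S)-2-methyl-3-oxo-5-(prop-1-en-2-yl)-2,3-dihydrofuran-2-yl]acetaldehyde; 24 methyl (2Z,4R)-4-[(tert-butyldimethylsilyl)oxy]-2-[(4,4,5,5-tetramethyl-1,3,2-dioxaborolan-2-yl)methyl]hexa-2,5-dienoate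
Product: 26 (2S)-2-{[(2S,3R)-3-[(1R)-1-[(tert-butyldimethylsilyl)oxy]prop-2-en-1-yl]-4-methylidene-5-oxooxolan-2-yl]methyl}-2-methyl-5-(prop-1-en-2-yl)furan-3(2H)-one, via hydroxy ester 25 (not isolated)
Conditions: Sc(OTf)3 (10 mol %), toluene, 0 °C → rt; then TsOH·H2O (20 mol %), rt
Reagents that add atoms: none
Why: Lewis-acid-catalysed allylboration through a closed chair (Zimmerman–Traxler) transition state turns the boronate geometry into the anti C7/C8 relationship (trans lactone after lactonisation), while the aldehyde adds to the C7 face opposite the silyloxy group in the allylic-strain-minimised conformer (Felkin-type 1,2-induction), giving 7R,8S from the 6R reagent.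

Step 15
Reactants: 26 the silyl ether lactone from step 14
Product: 27 (2S)-2-{[(2S,3S)-3-[(1R)-1-hydroxyprop-2-en-1-yl]-4-methylidene-5-oxooxolan-2-yl]methyl}-2-methyl-5-(prop-1-en-2-yl)furan-3(2H)-one
Conditions: HF·pyridine, pyridine, THF, 0 °C → rt
Reagents that add atoms: none
Why: Buffered fluoride desilylation frees the C6 hydroxyl (still 6R) without adding to the α-methylene lactone or opening the furanone.

Step 16
Reactants: 27 the 6R allylic alcohol from step 15; 28 tiglic acid ((2E)-2-methylbut-2-enoic acid)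
Product: 29 (1S)-1-[(2S,3R)-2-{[(2S)-2-methyl-3-oxo-5-(prop-1-en-2-yl)-2,3-dihydrofuran-2-yl]methyl}-4-methylidene-5-oxooxolan-3-yl]prop-2-en-1-yl (2E)-2-methylbut-2-enoate
Conditions: PPh3, DIAD, toluene, 0 °C → rt
Reagents that add atoms: none
Why: Mitsunobu esterification displaces the activated C6 oxygen by tiglate in an SN2 step, inverting 6R to the required 6S while installing the ester.

Step 17
Reactants: 29 the tiglate diene from step 16
Product: 30 CNP0293168.2, (6S,7R,8S,10S)-6-(tigloyloxy)-3,10-epoxy-1-oxogermacra-2,4(Z),11(13)-trien-12,8-olide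
Conditions: second-generation Hoveyda–Grubbs catalyst (2 × 10 mol %), toluene, 1 mM, 100 °C, argon sparge
Reagents that add atoms: none
Why: Ring-closing metathesis between the vinyl and isopropenyl groups closes the nine-membered oxa-bridged ring (the ten-membered carbocycle) with loss of ethene, the ring size enforcing the 4Z trisubstituted alkene.

**Compound list**
1 | (R)-lactic acid | C[C@@H](O)C(=O)O | starting material
2 | (2R,5R)-2-tert-butyl-5-methyl-1,3-dioxolan-4-one | C[C@H]1O[C@@H](C(C)(C)C)OC1=O | intermediate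
3 | allyl bromide | C=CCBr | starting material
4 | lithium (2R)-2-tert-butyl-5-methyl-1,3-dioxol-4-olate (enolate of 2) | CC1=C([O-])O[C@H](C(C)(C)C)O1.[Li+] | intermediate (not isolated)
5 | (2R,5S)-2-tert-butyl-5-methyl-5-(prop-2-en-1-yl)-1,3-dioxolan-4-one | C[C@@]1(CC=C)O[C@@H](C(C)(C)C)OC1=O | intermediate
6 | (2R,5S)-2-tert-butyl-5-methyl-5-(1,2,4-trioxolan-3-ylmethyl)-1,3-dioxolan-4-one (both epimers at the trioxolane carbon) | C[C@@]1(CC2OCOO2)O[C@@H](C(C)(C)C)OC1=O | intermediate (not isolated)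
7 | 2-[(2R,4S)-2-tert-butyl-4-methyl-5-oxo-1,3-dioxolan-4-yl]acetaldehyde | C[C@@]1(CC=O)O[C@@H](C(C)(C)C)OC1=O | intermediate
8 | (2R,5S)-2-tert-butyl-5-(2-hydroxyethyl)-5-methyl-1,3-dioxolan-4-one | C[C@@]1(CCO)O[C@@H](C(C)(C)C)OC1=O | intermediate (not isolated)
9 | (3S)-3-hydroxy-3-methyloxolan-2-one | C[C@]1(O)CCOC1=O | intermediate
10 | 2-methylbut-1-en-3-yne | C=C(C)C#C | starting material
11 | (3-methylbut-3-en-1-yn-1-yl)lithium | [Li]C#CC(C)=C | intermediate (not isolated)
12 | (3S)-1,3-dihydroxy-3,7-dimethyloct-7-en-5-yn-4-one (in equilibrium with its cyclic hemiketal) | C=C(C)C#CC(=O)[C@@](C)(O)CCO | intermediate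
13 | (3S)-5-(diethylamino)-1,3-dihydroxy-3,7-dimethylocta-5,7-dien-4-one (alkene isomers) | C=C(C)C(=CC(=O)[C@@](C)(O)CCO)N(CC)CC | intermediate (not isolated)
14 | (2S)-2-(2-hydroxyethyl)-2-methyl-5-(prop-1-en-2-yl)furan-3(2H)-one | C=C(C)C1=CC(=O)[C@](C)(CCO)O1 | intermediate
15 | 2-[(2S)-2-methyl-3-oxo-5-(prop-1-en-2-yl)-2,3-dihydrofuran-2-yl]acetaldehyde | C=C(C)C1=CC(=O)[C@](C)(CC=O)O1 | intermediate
16 | (2R)-but-3-ene-1,2-diol | C=C[C@@H](O)CO | starting material
17 | (3R)-3,4-bis[(tert-butyldimethylsilyl)oxy]but-1-ene | C=C[C@@H](O[Si](C)(C)C(C)(C)C)CO[Si](C)(C)C(C)(C)C | intermediate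
18 | (2R)-2-[(tert-butyldimethylsilyl)oxy]but-3-en-1-ol | C=C[C@@H](O[Si](C)(C)C(C)(C)C)CO | intermediate
19 | (2R)-2-[(tert-butyldimethylsilyl)oxy]but-3-enal | C=C[C@@H](O[Si](C)(C)C(C)(C)C)C=O | intermediate
20 | (3R)-1,1-dibromo-3-[(tert-butyldimethylsilyl)oxy]penta-1,4-diene | C=C[C@@H](O[Si](C)(C)C(C)(C)C)C=C(Br)Br | intermediate
21 | [(3R)-3-[(tert-butyldimethylsilyl)oxy]pent-4-en-1-yn-1-yl]lithium | C=C[C@@H](O[Si](C)(C)C(C)(C)C)C#C[Li] | intermediate (not isolated)
22 | methyl (4R)-4-[(tert-butyldimethylsilyl)oxy]hex-5-en-2-ynoate | C=C[C@@H](O[Si](C)(C)C(C)(C)C)C#CC(=O)OC | intermediate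
23 | methyl (2E,4R)-4-[(tert-butyldimethylsilyl)oxy]-2-(diisobutylalumanyl)hexa-2,5-dienoate | C=C[C@@H](O[Si](C)(C)C(C)(C)C)/C=C(/[Al](CC(C)C)CC(C)C)C(=O)OC | intermediate (not isolated)
24 | methyl (2Z,4R)-4-[(tert-butyldimethylsilyl)oxy]-2-[(4,4,5,5-tetramethyl-1,3,2-dioxaborolan-2-yl)methyl]hexa-2,5-dienoate | C=C[C@@H](O[Si](C)(C)C(C)(C)C)/C=C(/CB1OC(C)(C)C(C)(C)O1)C(=O)OC | intermediate
25 | methyl (3R,4S)-3-[(1R)-1-[(tert-butyldimethylsilyl)oxy]prop-2-en-1-yl]-4-hydroxy-2-methylidene-5-[(2S)-2-methyl-3-oxo-5-(prop-1-en-2-yl)-2,3-dihydrofuran-2-yl]pentanoate | C=C(C(=O)OC)[C@@H]([C@H](O[Si](C)(C)C(C)(C)C)C=C)[C@@H](O)C[C@]1(C)OC(=CC1=O)C(C)=C | intermediate (not isolated)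
26 | (2S)-2-{[(2S,3R)-3-[(1R)-1-[(tert-butyldimethylsilyl)oxy]prop-2-en-1-yl]-4-methylidene-5-oxooxolan-2-yl]methyl}-2-methyl-5-(prop-1-en-2-yl)furan-3(2H)-one | C=C1C(=O)O[C@@H](C[C@]2(C)OC(=CC2=O)C(C)=C)[C@@H]1[C@H](O[Si](C)(C)C(C)(C)C)C=C | intermediate
27 | (2S)-2-{[(2S,3S)-3-[(1R)-1-hydroxyprop-2-en-1-yl]-4-methylidene-5-oxooxolan-2-yl]methyl}-2-methyl-5-(prop-1-en-2-yl)furan-3(2H)-one | C=C1C(=O)O[C@@H](C[C@]2(C)OC(=CC2=O)C(C)=C)[C@@H]1[C@H](O)C=C | intermediate
28 | tiglic acid, (2E)-2-methylbut-2-enoic acid | C/C=C(\C)C(=O)O | starting material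
29 | (1S)-1-[(2S,3R)-2-{[(2S)-2-methyl-3-oxo-5-(prop-1-en-2-yl)-2,3-dihydrofuran-2-yl]methyl}-4-methylidene-5-oxooxolan-3-yl]prop-2-en-1-yl (2E)-2-methylbut-2-enoate | C=C1C(=O)O[C@@H](C[C@]2(C)OC(=CC2=O)C(C)=C)[C@@H]1[C@@H](OC(=O)/C(C)=C/C)C=C | intermediate
30 | CNP0293168.2, (6S,7R,8S,10S)-6-(tigloyloxy)-3,10-epoxy-1-oxogermacra-2,4(Z),11(13)-trien-12,8-olide | C=C1C(=O)O[C@H]2C[C@]3(C)OC(=CC3=O)/C(C)=C\[C@H](OC(=O)/C(C)=C/C)[C@H]12 | target

**Totals**
Total step count: 17. Longest linear sequence: 11 steps (steps 1–7, then 14–17); the west branch (steps 8–13) runs in parallel and joins at step 14.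

**Steps most likely to fail**

Step 14 (fragment union). The facial selectivity relative to the C6 silyloxy centre is predicted from a model, not demonstrated, and aldehyde 15 may lose the furanone oxygen by β-elimination under Lewis acid. The fallback replaces acyclic 1,2-induction by ring control and sets out from boronate 24 (with aldehyde 15 unchanged). Desilylation of 24 with HF·pyridine lets the freed hydroxyl close onto the cis ester to give (5R)-5-ethenyl-3-[(4,4,5,5-tetramethyl-1,3,2-dioxaborolan-2-yl)methyl]furan-2(5H)-one F1, whose allyl geometry is locked by the ring. Its Sc(OTf)3-catalysed addition to 15 must occur on the ring face away from the vinyl group and through the same chair, giving (2S)-2-{(2S)-2-[(2R,3R)-2-ethenyl-4-methylidene-5-oxooxolan-3-yl]-2-hydroxyethyl}-2-methyl-5-(prop-1-en-2-yl)furan-3(2H)-one F2. F2 has the C6, C7 and C8 configurations of 27 but the lactone closed on the C6 oxygen. Equilibrating acyl migration (cat. DBU, THF, with recycling of unchanged F2) moves the lactone to the C8 oxygen, and the route is rejoined at compound 27. The position of this equilibrium is not known in advance.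

Step 16 (Mitsunobu inversion). The alcohol is hindered, allylic and next to a branched carbon, so elimination, SN2' attack or slow reaction with the weakly acidic tiglic acid are possible. The fallback sets out from alcohol 27 and separates inversion from acylation. A Mitsunobu reaction with formic acid (a small, stronger acid) gives the inverted (1S)-1-[(2S,3R)-2-{[(2S)-2-methyl-3-oxo-5-(prop-1-en-2-yl)-2,3-dihydrofuran-2-yl]methyl}-4-methylidene-5-oxooxolan-3-yl]prop-2-en-1-yl formate F3. Brief aq. NaHCO3 in THF/MeOH at 0 °C cleaves the formate to (2S)-2-{[(2S,3S)-3-[(1S)-1-hydroxyprop-2-en-1-yl]-4-methylidene-5-oxooxolan-2-yl]methyl}-2-methyl-5-(prop-1-en-2-yl)furan-3(2H)-one F4. F4 is acylated with retention by tiglic acid 28 under Yamaguchi conditions (2,4,6-trichlorobenzoyl chloride, Et3N, then DMAP, toluene), rejoining the route at compound 29.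

Step 17 (ring-closing metathesis). The catalyst must engage a deactivated 1,1-disubstituted alkene on the furanone and close a strained ring next to an allylic ester. The fallback sets out from alcohol 27 and moves the ring closure ahead of the esterification: the free allylic hydroxyl speeds up ruthenium carbene formation and removes the bulky ester from the reacting alkene. Metathesis of 27 under the same catalyst gives the macrocyclic (6R,7S,8S,10S)-6-hydroxy-3,10-epoxy-1-oxogermacra-2,4(Z),11(13)-trien-12,8-olide F5. Mitsunobu esterification of F5 with tiglic acid 28 (PPh3, DIAD) then inverts C6 and gives the target, rejoining the route at compound 30.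

**Further compounds**
F1 | step 14 | (5R)-5-ethenyl-3-[(4,4,5,5-tetramethyl-1,3,2-dioxaborolan-2-yl)methyl]furan-2(5H)-one | C=C[C@H]1OC(=O)C(CB2OC(C)(C)C(C)(C)O2)=C1
F2 | step 14 | (2S)-2-{(2S)-2-[(2R,3R)-2-ethenyl-4-methylidene-5-oxooxolan-3-yl]-2-hydroxyethyl}-2-methyl-5-(prop-1-en-2-yl)furan-3(2H)-one | C=C1C(=O)O[C@H](C=C)[C@H]1[C@@H](O)C[C@]2(C)OC(=CC2=O)C(C)=C
F3 | step 16 | (1S)-1-[(2S,3R)-2-{[(2S)-2-methyl-3-oxo-5-(prop-1-en-2-yl)-2,3-dihydrofuran-2-yl]methyl}-4-methylidene-5-oxooxolan-3-yl]prop-2-en-1-yl formate | C=C1C(=O)O[C@@H](C[C@]2(C)OC(=CC2=O)C(C)=C)[C@@H]1[C@@H](OC=O)C=C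
F4 | step 16 | (2S)-2-{[(2S,3S)-3-[(1S)-1-hydroxyprop-2-en-1-yl]-4-methylidene-5-oxooxolan-2-yl]methyl}-2-methyl-5-(prop-1-en-2-yl)furan-3(2H)-one | C=C1C(=O)O[C@@H](C[C@]2(C)OC(=CC2=O)C(C)=C)[C@@H]1[C@@H](O)C=C
F5 | step 17 | (6R,7S,8S,10S)-6-hydroxy-3,10-epoxy-1-oxogermacra-2,4(Z),11(13)-trien-12,8-olide | C=C1C(=O)O[C@H]2C[C@]3(C)OC(=CC3=O)/C(C)=C\[C@@H](O)[C@H]12
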